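**Strategy**

- Cuts, in retrosynthetic order: the two O–benzyl bonds that mask the catechol; the lactone O1–C5 bond, with C5 traced back to a propenyl group; the ring bond C3–C4 (lignan C8′–C8) as the σ-bond of an ester-enolate Claisen shift; the ester C(=O)–O bond; and, in the alcohol half, the ArCH2–C(sp) bond.
- Enabling feature: in the butanolide ring, C3 and C4 are neighbouring CH centres that each hold an arylmethyl arm. C3 sits on the carbonyl carbon C2 and C4 on the one-carbon OCH2 unit C5, so C2–C3–C4–C5 is a γ,δ-unsaturated acid in disguise once C5 is read as the stump of an alkene.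
- Forward order: benzyl-protected dihydrocaffeic acid and an (R)-configured E-allylic alcohol (veratryl bromide plus (R)-but-3-yn-2-ol, then trans reduction) are first tied together through an ester oxygen. The [3,3] shift exchanges that C–O link for the central C–C bond. The lactone, the only ring made, closes last after the propenyl group is trimmed to CH2OH, and hydrogenolysis then uncovers the catechol.
- Stereochemistry: the purchased carbinol centre is the only chiral input and is relayed to C4 by 1,3-transfer through a chair. C3 is fixed relative to C4 by the ketene acetal geometry, and the trans ring relationship is backed by base equilibration of the lactone.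

Key step: step 7

Remark: lactone positions are numbered O1, C2 (C=O), C3, C4, C5 (OCH2); purchased (R)-but-3-yn-2-ol is taken as enantiomerically pure and LiN(i-Pr)2 is taken from a commercial solution.

**Route**

Step 1
Reactants: 1 3-(3,4-dihydroxyphenyl)propanoic acid (dihydrocaffeic acid)
Product: 2 benzyl 3-[3,4-bis(benzyloxy)phenyl]propanoate
Conditions: BnBr (3.5 equiv), K2CO3, DMF, 60 °C, under N2
Reagents that add atoms: benzyl bromide, BrCc1ccccc1
Why: Under K2CO3 the carboxylate and both phenoxides each displace bromide from benzyl bromide (Williamson etherification plus carboxylate O-alkylation), so all three acidic groups are capped in one operation, and exclusion of air keeps the free catechol from oxidising before it is alkylated.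

Step 2
Reactants: 2 benzyl 3-[3,4-bis(benzyloxy)phenyl]propanoate
Product: 3 3-[3,4-bis(benzyloxy)phenyl]propanoic acid
Conditions: LiOH, THF/MeOH/H2O, 50 °C; then 1 M HCl
Reagents that add atoms: lithium hydroxide, [Li+].[OH-]
Why: Hydroxide attacks only the ester carbonyl (saponification by acyl substitution) and releases benzyl alcohol, whereas the two aryl benzyl ethers have no pathway for cleavage in aqueous base.

Step 3
Reactants: 4 3,4-dimethoxybenzyl alcohol (veratryl alcohol)
Product: 5 3,4-dimethoxybenzyl bromide
Conditions: PBr3 (0.4 equiv), Et2O, 0 °C; used at once without storage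
Reagents that add atoms: phosphorus tribromide, BrP(Br)Br
Why: The benzylic alcohol is converted through its phosphite ester into the bromide by bromide displacement (PBr3 bromination of an alcohol), which is fast at 0 °C for an electron-rich benzyl system, and immediate use avoids self-condensation of the labile product.

Step 4
Reactants: 5 3,4-dimethoxybenzyl bromide; 6 (R)-but-3-yn-2-ol
Product: 8 (R)-5-(3,4-dimethoxyphenyl)pent-3-yn-2-ol, via dimagnesium alkynide 7 (not isolated)
Conditions: 6 (1.3 equiv), EtMgBr (2 equiv per 6), THF, 0 → 40 °C; CuCl (10 mol%), then 5, THF, 50 °C; sat. aq NH4Cl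
Reagents that add atoms: none
Why: Two equivalents of EtMgBr remove the hydroxyl and acetylenic protons, and under CuCl catalysis the alkynyl carbon of 7 displaces the benzylic bromide (copper-catalysed alkynyl Grignard–benzyl halide coupling), the magnesium alkoxide being too poor a nucleophile to compete and the carbinol stereocentre taking no part.

Step 5
Reactants: 8 (R)-5-(3,4-dimethoxyphenyl)pent-3-yn-2-ol
Product: 10 (R,E)-5-(3,4-dimethoxyphenyl)pent-3-en-2-ol, via cyclic alkenylalanate 9 (not isolated)
Conditions: NaAlH2(OCH2CH2OMe)2 (Red-Al, 2 equiv), THF, 0 °C → rt; aq KNaC4H4O6 (potassium sodium tartrate) work-up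
Reagents that add atoms: none
Why: The aluminium alkoxide formed at the propargylic hydroxyl delivers hydride to the nearer alkyne carbon while aluminium bonds to the farther one in a trans sense (hydroxyl-directed trans-hydroalumination), and protonolysis of the vinyl–Al bond of 9 with retention should leave only the E alkene, with the benzylic CH2 and the stereocentre untouched.

Step 6
Reactants: 3 3-[3,4-bis(benzyloxy)phenyl]propanoic acid; 10 (R,E)-5-(3,4-dimethoxyphenyl)pent-3-en-2-ol
Product: 11 (R,E)-5-(3,4-dimethoxyphenyl)pent-3-en-2-yl 3-[3,4-bis(benzyloxy)phenyl]propanoate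
Conditions: DCC, DMAP (cat.), CH2Cl2, 0 °C → rt
Reagents that add atoms: none
Why: DCC activates the carboxyl group and DMAP relays the acyl unit to the secondary allylic hydroxyl (Steglich esterification), so the carbinol C–O bond is never broken and both the R configuration and the E geometry are retained.

Step 7
Reactants: 11 (R,E)-5-(3,4-dimethoxyphenyl)pent-3-en-2-yl 3-[3,4-bis(benzyloxy)phenyl]propanoate
Product: 15 (2R,3S,4E)-2-[3,4-bis(benzyloxy)benzyl]-3-(3,4-dimethoxybenzyl)hex-4-enoic acid, via lithium enolate 12 (not isolated), via silyl ketene acetal 13 (not isolated), via silyl ester 14 (not isolated)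
Conditions: LiN(i-Pr)2, THF/DMPU (55:45), −78 °C; TBSCl, −78 °C → rt, then 60 °C; 1 M HCl, THF, rt
Reagents that add atoms: none
Why: In THF/DMPU the amide base removes a proton from the single enolisable CH2 through an open transition state to give enolate 12 with the arylmethyl group cis to O–Li, TBSCl fixes this geometry on oxygen as ketene acetal 13, and on warming 13 undergoes a concerted suprafacial [3,3]-sigmatropic shift through a chair in which the carbinol C–O bond breaks, the α-carbon bonds to the alkene carbon carrying the veratrylmethyl group and an E-propenyl double bond appears, after which hydrolysis of silyl ester 14 frees the acid. The closest known reaction type is the Ireland–Claisen rearrangement of esters of enantiopure secondary E-allylic alcohols with 1,3-chirality transfer. No ring is closed: only the open-chain C2–C3 bond of the hexenoic acid, the later C3–C4 bond of the lactone, is made. C3 of the acid (S) is controlled by the R carbinol, whose methyl group takes the equatorial position of the chair and so decides which face of the E-alkene terminus is bonded. C2 (R) is controlled by the ketene acetal geometry: with the arylmethyl group cis to OSi both arylmethyl groups are equatorial in the chair, which corresponds to the syn acid. The step therefore needs facial selectivity at the allyl terminus, secured by the pure E alkene from step 5 and the chair preference of an open-chain substrate, and syn selectivity, secured by the dipolar cosolvent, and any shortfall at C2 is repaired in step 8.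

Step 8
Reactants: 15 (2R,3S,4E)-2-[3,4-bis(benzyloxy)benzyl]-3-(3,4-dimethoxybenzyl)hex-4-enoic acid
Product: 18 (3R,4R)-3-[3,4-bis(benzyloxy)benzyl]-4-(3,4-dimethoxybenzyl)dihydrofuran-2(3H)-one, via ozonide 16 (not isolated), via hydroxy acid 17 (not isolated)
Conditions: O3, CH2Cl2, −78 °C, Sudan Red 7B end point; NaBH4, MeOH, −78 °C → rt; 2 M HCl, rt; crude lactone: DBU (0.2 equiv), toluene, 80 °C
Reagents that add atoms: ozone, [O-][O+]=O
Why: Ozone cleaves the only C=C bond by the Criegee sequence to ozonide 16 faster than it attacks the alkoxy-arenes when addition stops at the dye end point, NaBH4 reduces 16 straight to the primary alcohol 17 so that no α-branched aldehyde lingers, acid closes the five-membered lactone by attack of that hydroxyl on the carboxyl carbon (5-exo-trig acyl substitution), and DBU equilibrates any cis isomer at the enolisable C3 to the more stable trans lactone without touching C4.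

Step 9
Reactants: 18 (3R,4R)-3-[3,4-bis(benzyloxy)benzyl]-4-(3,4-dimethoxybenzyl)dihydrofuran-2(3H)-one
Product: 19 3'-O-demethylarctigenin [(3R,4R)-3-(3,4-dihydroxybenzyl)-4-(3,4-dimethoxybenzyl)dihydrofuran-2(3H)-one]
Conditions: H2 (1 atm), 10% Pd/C, EtOAc/MeOH, rt
Reagents that add atoms: none
Why: Palladium-catalysed hydrogenolysis cleaves the two benzylic C–O bonds of the aryl benzyl ethers, while the aryl methyl ethers, the lactone and both stereocentres, none of which is benzylic to oxygen, should be inert under these neutral conditions.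

**Compound list**

1 | 3-(3,4-dihydroxyphenyl)propanoic acid (dihydrocaffeic acid) | O=C(O)CCc1ccc(O)c(O)c1 | starting material
2 | benzyl 3-[3,4-bis(benzyloxy)phenyl]propanoate | O=C(OCc1ccccc1)CCc1ccc(OCc2ccccc2)c(OCc2ccccc2)c1 | intermediate
3 | 3-[3,4-bis(benzyloxy)phenyl]propanoic acid | O=C(O)CCc1ccc(OCc2ccccc2)c(OCc2ccccc2)c1 | intermediate
4 | 3,4-dimethoxybenzyl alcohol (veratryl alcohol) | COc1ccc(CO)cc1OC | starting material
5 | 3,4-dimethoxybenzyl bromide | COc1ccc(CBr)cc1OC | intermediate
6 | (R)-but-3-yn-2-ol | C[C@@H](O)C#C | starting material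
7 | bromomagnesium (R)-4-(bromomagnesio)but-3-yn-2-olate (dimagnesium alkynide) | C[C@@H](O[Mg]Br)C#C[Mg]Br | intermediate (not isolated)
8 | (R)-5-(3,4-dimethoxyphenyl)pent-3-yn-2-ol | C[C@@H](O)C#CCc1ccc(OC)c(OC)c1 | intermediate
9 | sodium (R)-3-(3,4-dimethoxybenzyl)-2,2-bis(2-methoxyethoxy)-5-methyl-2,5-dihydro-1,2-oxaaluminol-2-uide (cyclic alkenylalanate) | C[C@H]1O[Al-](OCCOC)(OCCOC)C(Cc2ccc(OC)c(OC)c2)=C1.[Na+] | intermediate (not isolated)
10 | (R,E)-5-(3,4-dimethoxyphenyl)pent-3-en-2-ol | C[C@@H](O)/C=C/Cc1ccc(OC)c(OC)c1 | intermediate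
11 | (R,E)-5-(3,4-dimethoxyphenyl)pent-3-en-2-yl 3-[3,4-bis(benzyloxy)phenyl]propanoate | C[C@@H](OC(=O)CCc1ccc(OCc2ccccc2)c(OCc2ccccc2)c1)/C=C/Cc1ccc(OC)c(OC)c1 | intermediate
12 | lithium enolate of 11 with O–Li cis to the 3,4-bis(benzyloxy)benzyl group | [Li]O/C(O[C@H](C)/C=C/Cc1ccc(OC)c(OC)c1)=C\Cc1ccc(OCc2ccccc2)c(OCc2ccccc2)c1 | intermediate (not isolated)
13 | (Z)-tert-butyldimethylsilyl ketene acetal of 11 (arylmethyl cis to OSi) | CC(C)(C)[Si](C)(C)O/C(O[C@H](C)/C=C/Cc1ccc(OC)c(OC)c1)=C\Cc1ccc(OCc2ccccc2)c(OCc2ccccc2)c1 | intermediate (not isolated)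
14 | tert-butyldimethylsilyl (2R,3S,4E)-2-[3,4-bis(benzyloxy)benzyl]-3-(3,4-dimethoxybenzyl)hex-4-enoate | COc1ccc(C[C@@H](/C=C/C)[C@@H](Cc2ccc(OCc3ccccc3)c(OCc3ccccc3)c2)C(=O)O[Si](C)(C)C(C)(C)C)cc1OC | intermediate (not isolated)
15 | (2R,3S,4E)-2-[3,4-bis(benzyloxy)benzyl]-3-(3,4-dimethoxybenzyl)hex-4-enoic acid | COc1ccc(C[C@@H](/C=C/C)[C@@H](Cc2ccc(OCc3ccccc3)c(OCc3ccccc3)c2)C(=O)O)cc1OC | intermediate
16 | (2R,3R)-2-[3,4-bis(benzyloxy)benzyl]-4-(3,4-dimethoxyphenyl)-3-(5-methyl-1,2,4-trioxolan-3-yl)butanoic acid (secondary ozonide of 15; trioxolane carbons unassigned) | COc1ccc(C[C@@H](C2OOC(C)O2)[C@@H](Cc2ccc(OCc3ccccc3)c(OCc3ccccc3)c2)C(=O)O)cc1OC | intermediate (not isolated)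
17 | (2R,3R)-2-[3,4-bis(benzyloxy)benzyl]-3-(3,4-dimethoxybenzyl)-4-hydroxybutanoic acid | COc1ccc(C[C@@H](CO)[C@@H](Cc2ccc(OCc3ccccc3)c(OCc3ccccc3)c2)C(=O)O)cc1OC | intermediate (not isolated)
18 | (3R,4R)-3-[3,4-bis(benzyloxy)benzyl]-4-(3,4-dimethoxybenzyl)dihydrofuran-2(3H)-one | COc1ccc(C[C@H]2COC(=O)[C@@H]2Cc2ccc(OCc3ccccc3)c(OCc3ccccc3)c2)cc1OC | intermediate
19 | 3'-O-demethylarctigenin [(3R,4R)-3-(3,4-dihydroxybenzyl)-4-(3,4-dimethoxybenzyl)dihydrofuran-2(3H)-one] | COc1ccc(C[C@H]2COC(=O)[C@@H]2Cc2ccc(O)c(O)c2)cc1OC | target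

**Step count**

Total steps: 9. Longest linear sequence: 7 steps (steps 3 to 9, from 3,4-dimethoxybenzyl alcohol); steps 1 and 2 form the convergent acid branch.

**Steps most likely to fail, with fallbacks**

Step 7. Incomplete control of the enolate geometry, slow enolisation or competing C-silylation would erode the syn selectivity and the conversion, leaving more C2 epimer than the later equilibration can comfortably absorb. The fallback sets out from alcohol 10 and rejoins the route at lactone 18. Alcohol 10 would be heated with triethyl orthoacetate and a trace of propanoic acid (Johnson–Claisen rearrangement: the same chair and the same 1,3-transfer, but no enolate geometry to control) to give ethyl (3R,4E)-3-(3,4-dimethoxybenzyl)hex-4-enoate F1. Ozonolysis with NaBH4 quench should give ethyl (R)-3-(3,4-dimethoxybenzyl)-4-hydroxybutanoate F2, which closes under acid to (R)-4-(3,4-dimethoxybenzyl)dihydrofuran-2(3H)-one F3. Deprotonation with LiN(SiMe3)2 in THF at −78 °C and alkylation with 3,4-bis(benzyloxy)benzyl bromide F4 (made from commercial 3,4-bis(benzyloxy)benzyl alcohol and PBr3) should enter anti to the C4 substituent and give 18 directly. The central C–C bond is still made by a Claisen shift, and C3 is then set by substrate-controlled lactone alkylation instead of by ketene acetal geometry.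

Step 4. Homocoupling of the electron-rich benzyl bromide, base-induced propargyl-to-allene isomerisation of the skipped aryl alkyne, or sluggish reaction of the poorly soluble dimagnesium species may lower the yield of the coupling. The fallback sets out from alkynol 6 (with bromide 5 as partner) and rejoins at allylic alcohol 10, bypassing 8. Silylation (TBSCl, imidazole) would give (R)-tert-butyl(but-3-yn-2-yloxy)dimethylsilane F5. Syn-hydroboration with pinacolborane catalysed by Cp2Zr(H)Cl should give (R,E)-tert-butyldimethyl{[4-(4,4,5,5-tetramethyl-1,3,2-dioxaborolan-2-yl)but-3-en-2-yl]oxy}silane F6. Suzuki–Miyaura coupling of F6 with 5 (Pd(PPh3)4, aq K2CO3, dioxane, 80 °C) should give (R,E)-tert-butyl{[5-(3,4-dimethoxyphenyl)pent-3-en-2-yl]oxy}dimethylsilane F7, and Bu4NF in THF removes the silyl group to give 10. The E geometry then comes from the syn-hydroboration, and no propargylic benzylic position is ever exposed to a strong base.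

Step 8. Over-oxidation of the two alkoxy-arenes or of the benzyl ethers by ozone, or epimerisation at the α-branched carbon if carbonyl intermediates persist, may degrade the material. The fallback sets out from acid 15 and rejoins at lactone 18. Methylation (MeI, K2CO3, DMF) would give methyl (2R,3S,4E)-2-[3,4-bis(benzyloxy)benzyl]-3-(3,4-dimethoxybenzyl)hex-4-enoate F8, the ester being chosen so that the intermediate diol cannot lactonise onto the wrong hydroxyl. Lemieux–Johnson cleavage (OsO4 cat., NaIO4, 2,6-lutidine, dioxane/H2O) should give methyl (2R,3R)-2-[3,4-bis(benzyloxy)benzyl]-3-(3,4-dimethoxybenzyl)-4-oxobutanoate F9. Immediate reduction with NaBH4 in MeOH at 0 °C should give methyl (2R,3R)-2-[3,4-bis(benzyloxy)benzyl]-3-(3,4-dimethoxybenzyl)-4-hydroxybutanoate F10, which lactonises with catalytic TsOH and, after the same DBU equilibration, gives 18.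

Further compounds
F1 | step 7 | ethyl (3R,4E)-3-(3,4-dimethoxybenzyl)hex-4-enoate | COc1ccc(C[C@@H](/C=C/C)CC(=O)OCC)cc1OC
F2 | step 7 | ethyl (R)-3-(3,4-dimethoxybenzyl)-4-hydroxybutanoate | COc1ccc(C[C@@H](CO)CC(=O)OCC)cc1OC
F3 | step 7 | (R)-4-(3,4-dimethoxybenzyl)dihydrofuran-2(3H)-one | COc1ccc(C[C@H]2COC(=O)C2)cc1OC
F4 | step 7 | 3,4-bis(benzyloxy)benzyl bromide | BrCc1ccc(OCc2ccccc2)c(OCc2ccccc2)c1
F5 | step 4 | (R)-tert-butyl(but-3-yn-2-yloxy)dimethylsilane | C[C@@H](O[Si](C)(C)C(C)(C)C)C#C
F6 | step 4 | (R,E)-tert-butyldimethyl{[4-(4,4,5,5-tetramethyl-1,3,2-dioxaborolan-2-yl)but-3-en-2-yl]oxy}silane | C[C@@H](O[Si](C)(C)C(C)(C)C)/C=C/B1OC(C)(C)C(C)(C)O1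
F7 | step 4 | (R,E)-tert-butyl{[5-(3,4-dimethoxyphenyl)pent-3-en-2-yl]oxy}dimethylsilane | C[C@@H](O[Si](C)(C)C(C)(C)C)/C=C/Cc1ccc(OC)c(OC)c1
F8 | step 8 | methyl (2R,3S,4E)-2-[3,4-bis(benzyloxy)benzyl]-3-(3,4-dimethoxybenzyl)hex-4-enoate | COc1ccc(C[C@@H](/C=C/C)[C@@H](Cc2ccc(OCc3ccccc3)c(OCc3ccccc3)c2)C(=O)OC)cc1OC
F9 | step 8 | methyl (2R,3R)-2-[3,4-bis(benzyloxy)benzyl]-3-(3,4-dimethoxybenzyl)-4-oxobutanoate | COc1ccc(C[C@@H](C=O)[C@@H](Cc2ccc(OCc3ccccc3)c(OCc3ccccc3)c2)C(=O)OC)cc1OC
F10 | step 8 | methyl (2R,3R)-2-[3,4-bis(benzyloxy)benzyl]-3-(3,4-dimethoxybenzyl)-4-hydroxybutanoate | COc1ccc(C[C@@H](CO)[C@@H](Cc2ccc(OCc3ccccc3)c(OCc3ccccc3)c2)C(=O)OC)cc1OC
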